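A closed, stirred flask is what both earlier runs used, and south-east is a closed flask with Tuesday's charge, so I read Tuesday's curve forward.

| flask | starting material | coupling partner | free catalyst | remark | time |
|---|---|---|---|---|---|
| Tuesday's | 10 mM | 11 mM | 5 µM | run made earlier |  |
| Wednesday's | 20 mM | 11 mM | 5 µM | run made earlier |  |
| south | 10 mM (fed, over 4.00 d) | 11.0 mM | 5.0 µM | a stirred flask in which starting material is dosed at a steady rate over 4.00 d without added volume, worked up at 4.0 d | 4.0 d |
| south-east | 10 mM | 11.0 mM | 5.0 µM | a closed flask charged with all of it at once and left for 4.0 d | 4.0 d |
| north | 10 mM | 11.0 mM (fed, over 4.00 d) | 5.0 µM | a stirred flask in which coupling partner is dosed at a steady rate over 4.00 d without added volume, worked up at 4.0 d | 4.0 d |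
| east | 10 mM | 11.0 mM | 5.0 µM | a single well-mixed tank run continuously and read at steady state, 4.0 d in it on average |  |

| Tuesday's: time / d | Tuesday's: product / % | Wednesday's: time / h | Wednesday's: product / % |
|---|---|---|---|
| 0.208 | 53.8 | 1.50 | 14.7 |
| 0.625 | 89.2 | 3.00 | 23.9 |
| 1.04 | 97.6 | 5.00 | 29.9 |
| 1.67 | 98.8 | 10.0 | 43.9 |
| 2.50 | 99.9 | 20.0 | 50.8 |

(scatter of a reading: 1 percentage point)

* the set-up with the highest amount of product at the outlet or at the end, in percent of the starting material put in ("none" if the first two lie within 2 percentage points) (south / south-east / north / east / none)
* amount of product at the outlet or at the end, in percent of the starting material put in, south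
* amount of product at the outlet or at the end, in percent of the starting material put in, south-east
* amount of product at the outlet or at the end, in percent of the starting material put in, north
* amount of product at the outlet or at the end, in percent of the starting material put in, east

- the stated concentrations are those of everything mixed, before any reaction; amounts are the same in each set-up
- reactions considered so far: coupling partner + free catalyst -> catalyst intermediate A; starting material + catalyst intermediate A <-> catalyst intermediate B; catalyst intermediate B <-> free catalyst + product; free catalyst -> spent catalyst
- the feed brings no volume worth counting
- the earlier runs were made in a closed, stirred flask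

Tuesday's first reading, 53.8% product at 0.208 d, gave a half-life of 0.187 d if the loss is first order. So 4.0 d holds 21.4 half-lives, and I called this the half-life count, the time on hand divided by Tuesday's half-life.

By my estimate, that many halvings left south-east 3.55 nM of starting material. Its charge of 10 mM lies below the 11.0 mM of coupling partner, so starting material is the limiting reagent, and I committed to >99.9% product. For south, dosed steadily, I reckoned on about one lifetime's worth of feed standing at the end, one over the count times ln two. That is 6.73% of the charge, so 93.3% product, less than south-east, and south-east was my pick for best.

The weak link was resting the count on one early reading. Wednesday's run, with 20 mM of starting material, reached 50.8% at 20.0 h, so I kept Tuesday's half-life for south-east, which has Tuesday's charges, and used it for south as a rougher estimate. Reforged on the reading of 89.2% at 0.625 d, the half-life became 0.195 d and the count 20.5, and my commitment stood.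

The forecast gave 99.7% for south-east, 92% for south, 45% for north and 83% for east, with south-east as best, noting that “Tuesday looks first order in starting material, but with coupling partner only slightly in excess, this does not separate the two steps”.

South-east gave 100%, south 94.7%, north 96.9% and east 94.0%, and the best was south-east.

    coupling partner + free catalyst → catalyst intermediate A (k = 50500 /M/h)
    starting material + catalyst intermediate A ⇌ catalyst intermediate B (K = 1110 /M, k = 74600 /M/h)
    catalyst intermediate B ⇌ free catalyst + product (K = 0.0180 M, k = 39100 /h)
    free catalyst → spent catalyst (k = 2.39 × 10⁻⁴ /h)

At 2.00 d south-east held 0.0195% of the starting material charged, less than the 0.0601% that the count gives for that time. East is a single tank with 4.0 d of stay on average, and a first-order tank at steady state keeps one over one plus the count times ln two. Tuesday's half-life makes that 6.32%, and east's outlet carried 6.03% of the starting material charged.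

The runs are calculated for substances that don't exist; noise was put on by code.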